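You charge 0.80 M of each substrate and 0.88 M of partner, which is less than the two substrates together. Partner is the limiting reagent, and its charge covers 55.0% of them. This flask has been followed to 40.0 h.

in all of them: left-handed substrate 0.80 M; right-handed substrate 0.80 M; precatalyst 40 mM
- south-east: partner 0.88 M; the very flask that is asked about, followed so far
- flask: partner 0.880 M; time 3.0 d

south-east run (percent of the left-handed substrate and right-handed substrate together charged)

| time / h | left-handed product / % | right-handed product / % | left-handed substrate / % |
|---|---|---|---|
| 10.0 | 11.8 | 16.4 | 37.7 |
| 20.0 | 17.4 | 24.6 | 31.4 |
| 25.0 | 19.5 | 27.1 | 29.8 |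
| 40.0 | 22.6 | 30.1 | 27.7 |

(each reading ± 0.5 percentage points)

- excess of left-handed product over right-handed product in the product at 4.0 h
- excess of left-handed product over right-handed product in the product at 3.0 d
- part of the left-handed substrate and right-handed substrate charged together that has reacted at 3.0 d

The zero of your scale is the symmetric case: a ratio of one and an excess of zero. The products at 40.0 h give a reading of 1.53, with the scatter of those readings. That ratio, the log of the fraction of right-handed substrate left over the same log for the left-handed substrate, is the selectivity factor.

Now draw the curve. At zero conversion that reading puts the excess at −21.0%. Taking the partner as first order, the reading at 10.0 h gives it a half-life of 9.64 h. So you reckon 13.7% conversion at 4.0 h.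

To turn conversion into excess, take the summed logs of the two fractions from the mean fraction left, and share them in the ratio of the factor. That gives −19.6% at 4.0 h. By 3.0 d that half-life has passed 7.47 times, so your curve levels at 54.7% conversion and an excess of −14.0%.

The forecast reads the run as “ordinary kinetic resolution” and gives −18.5%, −13.2% and 54.7%. Its early and late excesses differ a little from yours.

The flask gives −19.7%, −13.7% and 53.3%, each within the forecast's margins.

    free catalyst + left-handed substrate ⇌ catalyst intermediate A (K = 0.830 M⁻¹, k = 4.20 M⁻¹ min⁻¹)
    free catalyst + right-handed substrate ⇌ catalyst intermediate B (K = 3.80 M⁻¹, k = 8.00 M⁻¹ min⁻¹)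
    partner + catalyst intermediate A → free catalyst + left-handed product (k = 0.280 M⁻¹ min⁻¹)
    partner + catalyst intermediate B → free catalyst + right-handed product (k = 0.0930 M⁻¹ min⁻¹)
    partner + precatalyst → free catalyst + spent reagent (k = 0.00310 M⁻¹ min⁻¹)
    free catalyst → spent catalyst (k = 7.60 × 10⁻⁷ min⁻¹)
    2 free catalyst ⇌ resting dimer, settled at all times (K = 230 M⁻¹)

At 0.366 d in this flask, catalyst intermediate A falls back 40 times faster than it goes on. The binding constants favour the right-handed substrate by 4.58, the partner rate constants favour the left-handed route by 3.01, and their quotient is 1.52. At 3.00 d this flask has 39% of its right-handed and 54% of its left-handed substrate left, a factor of 1.53. The neighbour flask with 1.5 M of partner reaches 87.9% conversion, where your factor gives −6.38% and that flask stands at −5.77%.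

Readings and results stem from a simulated flask on assumed constants; the scatter is artificial.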